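The numbers are assumed; the run is a simulation.

You have 3 questions on one flask, and one constant carries them.

    target ⇌ product in the second phase, rate k1*([target] - [product in the second phase]/K1) per volume of the first phase (K1 = 2.26, k1 = 0.0267 /s)
    target → decomposed product (k2 = 2.51 × 10⁻⁴ /s)
    substrate + reagent in the reaction phase ⇌ target (K3 = 140 /M, k3 = 0.0151 /M/s)
    reagent in the reaction phase ⇌ reagent in the second phase, rate k4*([reagent in the reaction phase] - [reagent in the second phase]/K4) per volume of the first phase (K4 = 0.79, k4 = 0.0395 /s)

substrate 20 mM; reagent in the second phase 60.0 mM; time 15 min; volume of the second phase over the first 0.25

- amounts and yields of target count product in the second phase too
- in the second phase: reagent in the second phase, product in the second phase; everything else is in the first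
- charges count per volume of the first phase; a concentration in a rate is the amount of a species over the volume of its own phase; every rate counts per litre of the first phase
- run time (flask): 15 min

- amount of target and product in the second phase together at 15 min, in percent of the substrate charged
- the change that raises the amount of target and product in the second phase together at 15 min, in percent of the substrate charged most ("none" if none brings more than 2 percentage points) (Sunday's / Thursday's / Friday's / none)
- amount of target and product in the second phase together at 15 min, in percent of the substrate charged, after Thursday's

- Sunday's: doubling the amount of reagent in the second phase, all else as stated
- Thursday's: doubling the transfer coefficient of step 4, all else as stated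
- Friday's: doubling the transfer coefficient of step 1, all else as stated

Start at the fast end of the ladder. Reagent relaxes towards its partition with a time of 4.18 s and target with a time of 13.5 s, so against 15 min you may take both transfers as settled. That leaves 50.1 mM of reagent free in the reaction phase, and a share of 63.9 % of target in the first phase, the rest being product in the second phase.

Next rung, and the quantity to carry: the free-reagent constant kf, the forward constant of step 3 times the reagent left free, 0.0454 /min, a pseudo-first-order constant with a time of 22.0 min. Formation is the rate-limiting step here, slower than either transfer. Slowest comes the loss of target by reversal and decomposition, which act on its first-phase share: call its constant L, 0.01376 /min, a time of 72.7 min.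

So I reckon this flask as two consecutive first-order steps, and my yield at time t is kf/(kf − L) × (exp(−L t) − exp(−kf t)), which gives 44.1 %. It holds free reagent at its starting value while each target made spends some, so I read it as high. Doubling the reagent doubles kf and adds 22 percentage points, while doubling a transfer coefficient halves a lag of seconds, so my choice is Sunday's, and after Thursday's I expect 44.3 %.

The forecast gives 41.3 % (from 40 % to 42.6 %), lower than my figure, then Sunday's, and 41.5 % after Thursday's (from 40.2 % to 42.8 %), on the ground that “the 15 min run is limited by the slow second-order formation of target”.

The simulation gives 41.4 %, Sunday's with a gain of 23 points, and 41.5 % after Thursday's. My figure for this flask stands 2.7 points above the simulation, and at 15.0 min the flask's reaction phase holds 42.6 mM of reagent against the 50.1 mM I reckoned with. Carry kf and L to the same flask read at 25 min: the reckoning gives 55.6 %. That flask holds 52.3 %, with 40.0 mM of reagent in the reaction phase.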